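**Retrosynthetic overview**
- Target ⇒ allylic aryl ether C–O bond: 2,4,6-trihydroxybenzophenone (para-OH) plus (2E,5S)-3,7-dimethylocta-2,7-diene-1,5-diol, joined last by a Mitsunobu reaction.
- Diol ⇒ syn methyl-alumination / hydroxymethylation of the terminal alkyne of (4S)-2-methylhept-1-en-6-yn-4-ol, which fixes the E-trisubstituted alkene.
- Alkynol ⇒ C4–C5 bond: catalytic enantioselective propargylation of 3-methylbut-3-enal with an allenylsilane under chiral silylium ion-pair (IDPi) organocatalysis; this sets the only stereocentre.
- Aldehyde ⇐ 3-methylbut-3-en-1-ol. No ring is formed; both benzene rings arrive in the benzophenone.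

Assumption: 2,4,6-trihydroxybenzophenone, 3-methylbut-3-en-1-ol and trimethyl(propa-1,2-dienyl)silane are taken as catalogue chemicals, and the IDPi antipode that gives Re-face attack (the S carbinol) is fixed by one Mosher-ester test run, both antipodes being available from (R)- or (S)-BINOL.

**Route**

Step 1
Reactants: 1 3-methylbut-3-en-1-ol
Product: 2 3-methylbut-3-enal
Conditions: DMP (1.1 equiv), CH2Cl2, 0 °C → rt, 1 h; cold NaHCO3/Na2S2O3 wash, dry, use as a titrated CH2Cl2 solution (not concentrated to dryness)
Reagents that add atoms: none
Why: Dess–Martin oxidation is fast and non-basic, so the volatile skipped (β,γ-unsaturated) aldehyde forms without isomerising to conjugated prenal; no stereocentre yet.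

Step 2
Reactants: 2 3-methylbut-3-enal; 3 trimethyl(propa-1,2-dien-1-yl)silane
Product: 5 (4S)-2-methylhept-1-en-6-yn-4-ol, via TMS ether 4 (not isolated)
Conditions: IDPi (BINOL-derived imidodiphosphorimidate, N-Tf core, 2 mol%) premixed with 3 (3–5 equiv), toluene/CH2Cl2, −78 → −40 °C, slow addition of 2; then 1 M HCl, THF, 0 °C
Reagents that add atoms: none
Why: Proposed new method: the IDPi acid is silylated by a little 3 to a chiral silylium ion pair that silylates the aldehyde oxygen; inside the confined imidodiphosphorimidate anion only the Re face of the O-silyl oxocarbenium is open, the allenylsilane attacks through its CH2 terminus (SE2′) to give a β-silyl-stabilised vinyl cation, and return of Me3Si+ to the anion unveils the terminal alkyne and turns the catalyst over, so the C4–C5 bond and the 4S centre are set in one metal-free event; closest known reactions are the IDPi-catalysed Hosomi–Sakurai allylation of aldehydes with allyltrimethylsilane and the TiCl4-mediated propargylation of aldehydes with allenylsilanes.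

Step 3
Reactants: 5 (4S)-2-methylhept-1-en-6-yn-4-ol
Product: 7 (2E,5S)-3,7-dimethylocta-2,7-diene-1,5-diol, via alkenylalane 6 (not isolated)
Conditions: AlMe3 (3.5 equiv), Cp2ZrCl2 (0.25 equiv), CH2Cl2, 0 °C → rt; volatiles off; n-BuLi, THF, −78 °C; (CH2O)n, −78 °C → rt; aq. Rochelle salt
Reagents that add atoms: trimethylaluminium C[Al](C)C; formaldehyde (from paraformaldehyde) C=O
Why: Negishi Zr-catalysed carboalumination adds CH3 and Al syn across the terminal alkyne with methyl at the internal carbon (the 1,1-disubstituted alkene and the aluminium alkoxide are inert), and the derived alanate is hydroxymethylated with retention, giving only the 2E alkene; C5 is untouched.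

Step 4
Reactants: 7 (2E,5S)-3,7-dimethylocta-2,7-diene-1,5-diol; 8 (2,4,6-trihydroxyphenyl)(phenyl)methanone
Product: 9 {2,6-dihydroxy-4-[(2E,5S)-5-hydroxy-3,7-dimethylocta-2,7-dien-1-yl]oxyphenyl}(phenyl)methanone
Conditions: 8 (1.5 equiv), PPh3 (1.2 equiv), DIAD (1.2 equiv, slow addition), THF, 0 °C → rt
Reagents that add atoms: none
Why: Mitsunobu etherification activates the primary allylic alcohol far faster than the secondary one and pairs it with the most acidic, unhindered para-OH of 8 (the ortho-OH groups are hydrogen-bonded to the carbonyl and flanked by the benzoyl group), and SN2 at C1 leaves the E-alkene and the C5 stereocentre unchanged.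

**Compound list**

1 | 3-methylbut-3-en-1-ol | C=C(C)CCO | starting material
2 | 3-methylbut-3-enal | C=C(C)CC=O | intermediate
3 | trimethyl(propa-1,2-dien-1-yl)silane | C=C=C[Si](C)(C)C | starting material
4 | trimethyl{[(4S)-2-methylhept-1-en-6-yn-4-yl]oxy}silane | C=C(C)C[C@H](O[Si](C)(C)C)CC#C | intermediate
5 | (4S)-2-methylhept-1-en-6-yn-4-ol | C=C(C)C[C@H](O)CC#C | intermediate
6 | [(1E,4S)-4-(dimethylalumanyloxy)-2,6-dimethylhepta-1,6-dien-1-yl]dimethylalumane | C=C(C)C[C@H](O[Al](C)C)C/C(C)=C/[Al](C)C | intermediate
7 | (2E,5S)-3,7-dimethylocta-2,7-diene-1,5-diol | C=C(C)C[C@H](O)C/C(C)=C/CO | intermediate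
8 | (2,4,6-trihydroxyphenyl)(phenyl)methanone | O=C(c1ccccc1)c1c(O)cc(O)cc1O | starting material
9 | {2,6-dihydroxy-4-[(2E,5S)-5-hydroxy-3,7-dimethylocta-2,7-dien-1-yl]oxyphenyl}(phenyl)methanone | C=C(C)C[C@H](O)C/C(C)=C/COc1cc(O)c(C(=O)c2ccccc2)c(O)c1 | target

**Totals**

Total step count: 4. Longest linear sequence: 4 steps (1 → 2 → 5 → 7 → 9).

**Steps most likely to fail**

Step 2 (the proposed new reaction). Allenylsilanes are weaker π-nucleophiles than allylsilanes. The 1,1-disubstituted alkene of 2 and 4 can compete for the silylated aldehyde and give Prins/ene oligomers. The silylated skipped enal can lose an α-proton to give the dienol silyl ether. The level and sense of induction are untested. Slow addition of 2 into excess 3 at low temperature is the built-in countermeasure. The fallback uses known chemistry and sets out from 2. It replaces the open silylium ion pair and silicon nucleophile by a closed six-membered boron transition state under chiral Brønsted acid catalysis: allenylboronic acid pinacol ester (1.5 equiv), (R)-TRIP phosphoric acid (5–10 mol%), 4 Å MS, toluene, −30 °C. The acid hydrogen-bonds the boronate oxygen and the formyl C–H, and Re-face attack by the accepted chair model gives the borate 4,4,5,5-tetramethyl-2-{[(4S)-2-methylhept-1-en-6-yn-4-yl]oxy}-1,3,2-dioxaborolane F1. Aqueous work-up hydrolyses it and the route is rejoined at 5. No cationic intermediate is involved, so the pendant alkene is innocent. The cost is a higher catalyst loading and an ee that is typically only about 80–90% for α-unbranched aliphatic aldehydes.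

Step 4. Possible problems are alkylation at an ortho-OH or twice, partial activation of the secondary alcohol, and some SN2′ attack. The fallback sets out from 7 and replaces redox condensation by classical phenoxide alkylation. Corey–Kim chlorination (NCS, Me2S, CH2Cl2, −20 → 0 °C) converts only the primary allylic alcohol into (4S,6E)-8-chloro-2,6-dimethylocta-1,6-dien-4-ol F4. The mono-potassium salt of 8 (K2CO3 1.0 equiv, acetone, 40 °C), in which the most acidic para-OH is the one ionised, is then O-alkylated by SN2, and the route is rejoined at 9.

Step 3. Carboalumination next to an aluminium alkoxide can stall or give a few percent of the regioisomer, and hydroxymethylation of the alanate with paraformaldehyde can be sluggish. The fallback sets out from 5 and builds the alkene by hydroxyl-directed hydroalumination instead of carbometalation. The alkoxide/acetylide dianion (n-BuLi 2.2 equiv, THF, −78 °C) is trapped with paraformaldehyde to give (5S)-7-methyloct-7-en-2-yne-1,5-diol F2. Red-Al (THF, 0 °C → rt; both alkoxides steer aluminium to C3), then I2 at −78 °C, gives (2Z,5S)-3-iodo-7-methylocta-2,7-diene-1,5-diol F3. Me2CuLi (excess, Et2O, 0 °C) replaces iodine by methyl with retention, and the route is rejoined at 7.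

**Further compounds**

F1 | step 2 | 4,4,5,5-tetramethyl-2-{[(4S)-2-methylhept-1-en-6-yn-4-yl]oxy}-1,3,2-dioxaborolane | C=C(C)C[C@H](OB1OC(C)(C)C(C)(C)O1)CC#C
F2 | step 3 | (5S)-7-methyloct-7-en-2-yne-1,5-diol | C=C(C)C[C@H](O)CC#CCO
F3 | step 3 | (2Z,5S)-3-iodo-7-methylocta-2,7-diene-1,5-diol | C=C(C)C[C@H](O)C/C(I)=C/CO
F4 | step 4 | (4S,6E)-8-chloro-2,6-dimethylocta-1,6-dien-4-ol | C=C(C)C[C@H](O)C/C(C)=C/CCl
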